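**Retrosynthetic overview**

1. The target is a left half (rings A/B, 7(17)-ene, 18-oic acid), a central cyclohexene (ring C) and a right half (rings D/E, 8′(17′),12′E-diene, 18′-oic acid). The two decalins have mirror-image C4/C5/C9/C10 configurations, so the two tartrate enantiomers serve the two halves.
2. Disconnections: C11′–C12′ (sp3–sp2 Negishi coupling, last C–C bond); ring C by Diels–Alder reaction of the C12–C15 diene of the left half with acrolein (bonds C12–C14′ and C15–C15′); both acids come from silyl-protected CH2OH groups at the end.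
3. Rings A and B are formed together from an acyclic epoxy trienoate by a titanocene-mediated radical bicyclization that makes C4–C5 and then C9–C10, a radical copy of the epoxide-initiated cyclase folding of the biosynthesis.
4. Enabling feature: C4 (quaternary, CH3 plus oxidised carbon), the trans C5–C10 fusion with angular C20, and the equatorial C11 arm on C9 map onto a C3–C4 epoxide, an (E)-C5=C10 alkene and a C9=C11 enoate in 1,5-relationships; the C7 methylidene lies in the C6–C8 tether, where neither radical can reach it through a favourable ring size.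
5. Ring order: A then B (step 7), C (step 12); E then D (step 18, same manifold, mirror-image epoxide from farnesyl acetate) made separately; union in step 22.

Key step: step 7

Remark (numbering and shorthand): atoms carry labdane numbers, left half C1–C20 and right half C1′–C20′. C17/C17′ are the methylidene carbons on C7 and C8′, C18/C18′ the oxygenated carbons on C4/C4′, C19/C19′ and C20/C20′ the methyls on C4/C4′ and C10/C10′; ring C holds C12–C15, C15′ and C14′. "Unit L" is 4α-(tert-butyldimethylsilyloxymethyl)-4β,10β-dimethyl-7-methylidene-trans-decalin (5α-H, 9α-H) bonded through C9 (β, equatorial). "Unit R" is 4′β-(tert-butyldimethylsilyloxymethyl)-4′α,10′α-dimethyl-8′-methylidene-trans-decalin (5′β-H, 9′β-H) bonded through C9′ (α, equatorial).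

Remark (starting materials): compounds 1, 2, 5, 8, 16, 19 and 24 are taken as catalogue compounds.

**Route**

Step 1
Reactants: 1 pent-4-ynal; 2 ethyl 2-(triphenylphosphoranylidene)propanoate
Product: 3 ethyl (2E)-2-methylhept-2-en-6-ynoate
Conditions: 2 (1.1 equiv), CH2Cl2, rt
Reagents that add atoms: none
Why: Wittig olefination with a stabilised ylide should give the (E)-trisubstituted enoate and leaves the terminal alkyne untouched.

Step 2
Reactants: 3 ethyl (2E)-2-methylhept-2-en-6-ynoate
Product: 4 (2E)-2-methylhept-2-en-6-yn-1-ol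
Conditions: i-Bu2AlH (2.2 equiv), CH2Cl2, −78 → 0 °C
Reagents that add atoms: none
Why: 1,2-reduction of the conjugated ester with DIBAL-H gives the allylic alcohol needed for the later Sharpless epoxidation without changing the alkene geometry.

Step 3
Reactants: 4 (2E)-2-methylhept-2-en-6-yn-1-ol; 5 3-chloro-2-(chloromethyl)prop-1-ene
Product: 7 (2E,6E)-9-(chloromethyl)-2,6-dimethyldeca-2,6,9-trien-1-ol, via alkenylalane 6 (not isolated)
Conditions: Me3Al (3 equiv), Cp2ZrCl2 (0.25 equiv), CH2Cl2, 0 °C → rt; then 5 (5 equiv), Pd(PPh3)4 (5 mol %), THF, rt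
Reagents that add atoms: trimethylaluminium, C[Al](C)C
Why: Negishi zirconium-catalysed carboalumination adds methyl and aluminium syn across the alkyne (methyl to the internal carbon), fixing the (E)-C5=C10 alkene, and the alkenylalane is then allylated with retention under zerovalent palladium catalysis by the symmetrical dichloride used in excess, which installs the C7 methylidene and keeps one chloride for step 4.

Step 4
Reactants: 7 (2E,6E)-9-(chloromethyl)-2,6-dimethyldeca-2,6,9-trien-1-ol; 8 ethyl (2E)-3-(tributylstannyl)prop-2-enoate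
Product: 9 ethyl (2E,7E,11E)-13-hydroxy-8,12-dimethyl-5-methylidenetrideca-2,7,11-trienoate
Conditions: 8 (1.2 equiv), Pd2(dba)3 (2.5 mol %), P(2-furyl)3 (10 mol %), THF, 50 °C
Reagents that add atoms: none
Why: Stille coupling of the allylic chloride (π-allyl palladium with two identical CH2 termini, so no regiochemical choice) with the (E)-vinylstannane should give the skipped dienoate with retention of the enoate geometry under neutral conditions.

Step 5
Reactants: 9 ethyl (2E,7E,11E)-13-hydroxy-8,12-dimethyl-5-methylidenetrideca-2,7,11-trienoate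
Product: 10 ethyl (2E,7E)-10-[(2S,3S)-3-(hydroxymethyl)-3-methyloxiran-2-yl]-8-methyl-5-methylidenedeca-2,7-dienoate
Conditions: Ti(OiPr)4 (10 mol %), L-(+)-diethyl tartrate (12 mol %), t-BuOOH (2 equiv), 4 Å MS, CH2Cl2, −20 °C
Reagents that add atoms: tert-butyl hydroperoxide, CC(C)(C)OO
Why: Sharpless asymmetric epoxidation touches only the allylic alcohol alkene among the four C=C bonds, and L-(+)-tartrate delivers oxygen to the face that gives the (2S,3S)-epoxide, i.e. (S) at C3, which later fixes the absolute sense of folding.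

Step 6
Reactants: 10 ethyl (2E,7E)-10-[(2S,3S)-3-(hydroxymethyl)-3-methyloxiran-2-yl]-8-methyl-5-methylidenedeca-2,7-dienoate
Product: 11 tert-butyldimethylsilyl ether of 10
Conditions: TBSCl, imidazole, DMF, 0 °C → rt
Reagents that add atoms: tert-butyl(chloro)dimethylsilane, CC(C)(C)[Si](C)(C)Cl
Why: Standard silylation caps the primary hydroxyl so that it cannot bind titanium in step 7 and makes the C18 substituent the large group on C4.

Step 7
Reactants: 11 tert-butyldimethylsilyl ether of 10
Product: 12 ethyl 2-(3β-hydroxy-unit L)acetate (3-OH equatorial)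
Conditions: Cp2TiCl2 (2.5 equiv), Mn dust (8 equiv), THF (0.01 M in 11), rt; then 1 M aq. HCl
Reagents that add atoms: none
Why: Cp2TiCl (trivalent titanium, formed in the flask from Cp2TiCl2 and Mn) opens the epoxide homolytically at the tertiary C4–O bond, the C4 radical adds to C5 of the (E)-C5=C10 alkene, the tertiary C10 radical so formed adds to C9 of the electron-poor enoate, and the C11 α-ester radical is reduced by a second Cp2TiCl to a titanium enolate that is protonated on work-up. The closest known reaction type is the titanocene-mediated reductive radical cyclization of epoxypolyprenes (Nugent–RajanBabu epoxide opening followed by a polyene cascade), here ended by the conjugate radical addition known for epoxide-derived radicals and acrylates. Ring A closes by 6-endo-trig attack (C4–C5, giving the tertiary radical) and ring B by 6-exo-trig attack (C10–C9), both through chair transition states. C3 keeps the (S) configuration of the epoxide and its bulky O–Ti group lies equatorial, which fixes the absolute sense of folding; C4 is set by the planar radical turning its larger CH2OTBS group pseudo-equatorial (C19 methyl axial, cis to C20), C5 and C10 by anti addition across the (E)-alkene in the chair–chair array (trans fusion, C20 axial), and C9 by the enoate arm lying equatorial (H-9 axial, α). The step needs each radical to react only with its programmed partner: the C7 methylidene could be reached from C10 only by 4-exo or 5-endo closure and is not polarised, whereas the enoate is polarity-matched to the nucleophilic C10 radical, and high dilution keeps interception of the radicals by trivalent titanium slower than the ring closures.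

Step 8
Reactants: 12 ethyl 2-(3β-hydroxy-unit L)acetate
Product: 14 ethyl 2-(unit L)acetate, via imidazolyl thiocarbonate 13 (not isolated)
Conditions: 1,1′-thiocarbonyldiimidazole, DMAP (cat.), toluene, 90 °C; then Bu3SnH, AIBN (cat.), 110 °C
Reagents that add atoms: none
Why: Barton–McCombie deoxygenation removes the C3 hydroxyl through its imidazolyl thiocarbonate and a secondary C3 radical that is reduced by Bu3SnH, without creating or touching a stereocentre.

Step 9
Reactants: 14 ethyl 2-(unit L)acetate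
Product: 15 2-(unit L)acetaldehyde
Conditions: i-Bu2AlH (1.05 equiv), toluene, −78 °C
Reagents that add atoms: none
Why: DIBAL-H at −78 °C should stop at the aldehyde through the stable aluminium hemiacetal, with the silyl ether and the methylidene inert.

Step 10
Reactants: 15 2-(unit L)acetaldehyde; 16 2-(triphenylphosphoranylidene)propanal
Product: 17 (2E)-2-methyl-4-(unit L)but-2-enal
Conditions: 16 (1.5 equiv), toluene, 90 °C
Reagents that add atoms: none
Why: Wittig reaction with the formyl-stabilised ylide should give the (E)-2-methyl enal (C11 and CHO trans) selectively.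

Step 11
Reactants: 17 (2E)-2-methyl-4-(unit L)but-2-enal
Product: 18 (3E)-3-methyl-5-(unit L)penta-1,3-diene
Conditions: Ph3PCH3Br, KOtBu, THF, 0 °C
Reagents that add atoms: methyltriphenylphosphonium bromide, C[P+](c1ccccc1)(c1ccccc1)c1ccccc1.[Br-]
Why: Wittig methylenation of the enal completes the (12E)-configured 3-methyl-1,3-diene of the left half without touching the existing alkene geometry.

Step 12
Reactants: 18 (3E)-3-methyl-5-(unit L)penta-1,3-diene; 19 acrolein
Product: 20 (1S,2S)-3-methyl-2-[(unit L)methyl]cyclohex-3-ene-1-carbaldehyde (C12 and C14′ substituents cis)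
Conditions: 19 (5 equiv), (5R)-5-benzyl-2,2,3-trimethylimidazolidin-4-one hydrochloride (20 mol %), CH3CN/H2O 95:5, −10 °C
Reagents that add atoms: none
Why: In this iminium-catalysed Diels–Alder reaction the formyl-bearing carbon should bond to the substituted diene terminus C12 (the 1-alkyl group directs "ortho") through an endo transition state (cis C12/C14′), and the benzyl group of the (5R) catalyst shields one face of the dienophile so that (S) at C14′ and hence (S) at C12 are set under catalyst control, the decalin stereocentres being too remote to interfere.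

Step 13
Reactants: 20 (1S,2S)-3-methyl-2-[(unit L)methyl]cyclohex-3-ene-1-carbaldehyde
Product: 21 (5S,6S)-5-ethynyl-1-methyl-6-[(unit L)methyl]cyclohex-1-ene
Conditions: Me3SiCHN2, n-BuLi, THF, −78 → 0 °C
Reagents that add atoms: (trimethylsilyl)diazomethane, C[Si](C)(C)C=[N+]=[N-]
Why: In this Colvin rearrangement lithiated trimethylsilyldiazomethane adds to the aldehyde at −78 °C faster than it enolises it, and Peterson elimination, loss of N2 and a 1,2-hydrogen shift of the alkylidene carbene give the terminal alkyne with the cis C12/C14′ centres intact.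

Step 14
Reactants: 21 (5S,6S)-5-ethynyl-1-methyl-6-[(unit L)methyl]cyclohex-1-ene
Product: 23 (5S,6S)-5-[(1E)-1-iodoprop-1-en-2-yl]-1-methyl-6-[(unit L)methyl]cyclohex-1-ene, via alkenylalane 22 (not isolated)
Conditions: Me3Al (3 equiv), Cp2ZrCl2 (0.5 equiv), CH2Cl2, 0 °C → rt; then I2, THF, −30 °C
Reagents that add atoms: trimethylaluminium, C[Al](C)C; iodine, II
Why: Negishi carboalumination adds methyl (C16′, to C13′) and aluminium (to C12′) syn across the alkyne, and iodinolysis with retention gives the (E)-vinyl iodide with ring C and iodine trans.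

Step 15
Reactants: 24 (2E,6E)-farnesyl acetate
Product: 25 (2E,6E,10E)-12-hydroxy-3,7,11-trimethyldodeca-2,6,10-trien-1-yl acetate
Conditions: SeO2 (0.3 equiv), t-BuOOH (3 equiv), salicylic acid (0.1 equiv), CH2Cl2, rt
Reagents that add atoms: tert-butyl hydroperoxide, CC(C)(C)OO
Why: SeO2-catalysed allylic oxidation (ene reaction, then 2,3-sigmatropic shift) hydroxylates the (E)-methyl group of the terminal, most electron-rich trisubstituted alkene.

Step 16
Reactants: 25 (2E,6E,10E)-12-hydroxy-3,7,11-trimethyldodeca-2,6,10-trien-1-yl acetate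
Product: 26 (2E,6E)-9-[(2R,3R)-3-(hydroxymethyl)-3-methyloxiran-2-yl]-3,7-dimethylnona-2,6-dien-1-yl acetate
Conditions: Ti(OiPr)4 (10 mol %), D-(−)-diethyl tartrate (12 mol %), t-BuOOH (2 equiv), 4 Å MS, CH2Cl2, −20 °C
Reagents that add atoms: tert-butyl hydroperoxide, CC(C)(C)OO
Why: Sharpless asymmetric epoxidation with the enantiomeric tartrate gives the (2R,3R)-epoxide, the mirror-image initiator needed for the right half.

Step 17
Reactants: 26 (2E,6E)-9-[(2R,3R)-3-(hydroxymethyl)-3-methyloxiran-2-yl]-3,7-dimethylnona-2,6-dien-1-yl acetate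
Product: 27 tert-butyldimethylsilyl ether of 26
Conditions: TBSCl, imidazole, DMF, 0 °C → rt
Reagents that add atoms: tert-butyl(chloro)dimethylsilane, CC(C)(C)[Si](C)(C)Cl
Why: Standard silylation, for the same reasons as in step 6.

Step 18
Reactants: 27 tert-butyldimethylsilyl ether of 26
Product: 28 (3′α-hydroxy-unit R)methyl acetate (3′-OH equatorial)
Conditions: Cp2TiCl2 (2.2 equiv), Mn dust (8 equiv), THF (0.01 M), rt; then 1 M aq. HCl
Reagents that add atoms: none
Why: The same titanocene-mediated radical bicyclization as in step 7 (6-endo, then 6-endo) ends when the tertiary C8′ radical gives up a C17′ hydrogen atom to trivalent titanium to form the exocyclic 8′(17′)-alkene, and the (R)-configured C3′–O–Ti group, equatorial in the chair–chair array, sets the mirror-image trans-decalin with CH2OTBS equatorial on C4′ and the CH2OAc arm equatorial on C9′.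

Step 19
Reactants: 28 (3′α-hydroxy-unit R)methyl acetate
Product: 30 (unit R)methyl acetate, via imidazolyl thiocarbonate 29 (not isolated)
Conditions: 1,1′-thiocarbonyldiimidazole, DMAP (cat.), toluene, 90 °C; then Bu3SnH, AIBN (cat.), 110 °C
Reagents that add atoms: none
Why: Barton–McCombie deoxygenation of the C3′ hydroxyl, as in step 8.

Step 20
Reactants: 30 (unit R)methyl acetate
Product: 31 (unit R)methanol
Conditions: K2CO3, MeOH, rt
Reagents that add atoms: none
Why: Base-catalysed transesterification removes the acetate while the silyl ether is stable.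

Step 21
Reactants: 31 (unit R)methanol
Product: 32 (unit R)methyl iodide (C11′ iodide)
Conditions: I2, PPh3, imidazole, toluene, 0 → 40 °C
Reagents that add atoms: iodine, II
Why: Garegg–Samuelsson iodination converts the primary alcohol into the iodide through its alkoxyphosphonium salt; no stereocentre is involved.

Step 22
Reactants: 32 (unit R)methyl iodide; 23 (5S,6S)-5-[(1E)-1-iodoprop-1-en-2-yl]-1-methyl-6-[(unit L)methyl]cyclohex-1-ene
Product: 34 (5S,6S)-1-methyl-6-[(unit L)methyl]-5-[(2E)-4-(unit R)but-2-en-2-yl]cyclohex-1-ene, via alkylzinc iodide 33 (not isolated)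
Conditions: Zn dust, LiCl, THF, 40 °C; then 23, PdCl2(dppf) (5 mol %), THF/NMP, 50 °C
Reagents that add atoms: none
Why: In this Negishi cross-coupling zinc inserts into the primary C–I bond and the alkylzinc iodide couples with the (E)-vinyl iodide with retention of geometry, forming the C11′–C12′ bond and completing the carbon skeleton.

Step 23
Reactants: 34 (5S,6S)-1-methyl-6-[(unit L)methyl]-5-[(2E)-4-(unit R)but-2-en-2-yl]cyclohex-1-ene
Product: 35 18,18′-diol (34 with both silyl groups replaced by hydrogen)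
Conditions: Bu4NF, THF, 50 °C
Reagents that add atoms: none
Why: Fluoride cleaves both neopentyl silyl ethers and leaves the four alkenes untouched.

Step 24
Reactants: 35 18,18′-diol
Product: 36 18,18′-dial
Conditions: Dess–Martin periodinane, NaHCO3, CH2Cl2, rt
Reagents that add atoms: none
Why: Dess–Martin oxidation takes both primary alcohols to aldehydes that sit on quaternary carbons and therefore cannot epimerise.

Step 25
Reactants: 36 18,18′-dial
Product: 37 CNP0240573.1 (18,18′-dioic acid)
Conditions: NaClO2, NaH2PO4, 2-methylbut-2-ene, t-BuOH/THF/H2O, 0 °C → rt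
Reagents that add atoms: sodium chlorite, [Na+].[O-]Cl=O
Why: Pinnick oxidation converts both aldehydes to the carboxylic acids while 2-methylbut-2-ene scavenges hypochlorous acid and so protects the four alkenes.

**Compound list**

1 | pent-4-ynal | C#CCCC=O | starting material
2 | ethyl 2-(triphenylphosphoranylidene)propanoate | CCOC(=O)C(C)=P(c1ccccc1)(c1ccccc1)c1ccccc1 | starting material
3 | ethyl (2E)-2-methylhept-2-en-6-ynoate | C#CCC/C=C(\C)C(=O)OCC | intermediate
4 | (2E)-2-methylhept-2-en-6-yn-1-ol | C#CCC/C=C(\C)CO | intermediate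
5 | 3-chloro-2-(chloromethyl)prop-1-ene | C=C(CCl)CCl | starting material
6 | dimethyl{(1E,5E)-7-[(dimethylalumanyl)oxy]-2,6-dimethylhepta-1,5-dien-1-yl}alumane | C[Al](C)/C=C(\C)CC/C=C(\C)CO[Al](C)C | intermediate
7 | (2E,6E)-9-(chloromethyl)-2,6-dimethyldeca-2,6,9-trien-1-ol | OC/C(C)=C/CC/C(C)=C/CC(=C)CCl | intermediate
8 | ethyl (2E)-3-(tributylstannyl)prop-2-enoate | CCCC[Sn](CCCC)(CCCC)/C=C/C(=O)OCC | starting material
9 | ethyl (2E,7E,11E)-13-hydroxy-8,12-dimethyl-5-methylidenetrideca-2,7,11-trienoate | CCOC(=O)/C=C/CC(=C)C/C=C(\C)CC/C=C(\C)CO | intermediate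
10 | ethyl (2E,7E)-10-[(2S,3S)-3-(hydroxymethyl)-3-methyloxiran-2-yl]-8-methyl-5-methylidenedeca-2,7-dienoate | CCOC(=O)/C=C/CC(=C)C/C=C(\C)CC[C@@H]1O[C@@]1(C)CO | intermediate
11 | tert-butyldimethylsilyl ether of 10 | CCOC(=O)/C=C/CC(=C)C/C=C(\C)CC[C@@H]1O[C@@]1(C)CO[Si](C)(C)C(C)(C)C | intermediate
12 | ethyl 2-(3β-hydroxy-unit L)acetate | C=C1C[C@H](CC(=O)OCC)[C@@]2(C)CC[C@H](O)[C@@](C)(CO[Si](C)(C)C(C)(C)C)[C@@H]2C1 | intermediate
13 | 3β-O-(imidazol-1-ylcarbonothioyl) derivative of 12 | C=C1C[C@H](CC(=O)OCC)[C@@]2(C)CC[C@H](OC(=S)n3ccnc3)[C@@](C)(CO[Si](C)(C)C(C)(C)C)[C@@H]2C1 | intermediate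
14 | ethyl 2-(unit L)acetate | C=C1C[C@H](CC(=O)OCC)[C@@]2(C)CCC[C@@](C)(CO[Si](C)(C)C(C)(C)C)[C@@H]2C1 | intermediate
15 | 2-(unit L)acetaldehyde | C=C1C[C@H](CC=O)[C@@]2(C)CCC[C@@](C)(CO[Si](C)(C)C(C)(C)C)[C@@H]2C1 | intermediate
16 | 2-(triphenylphosphoranylidene)propanal | CC(C=O)=P(c1ccccc1)(c1ccccc1)c1ccccc1 | starting material
17 | (2E)-2-methyl-4-(unit L)but-2-enal | C=C1C[C@H](C/C=C(\C)C=O)[C@@]2(C)CCC[C@@](C)(CO[Si](C)(C)C(C)(C)C)[C@@H]2C1 | intermediate
18 | (3E)-3-methyl-5-(unit L)penta-1,3-diene | C=C1C[C@H](C/C=C(\C)C=C)[C@@]2(C)CCC[C@@](C)(CO[Si](C)(C)C(C)(C)C)[C@@H]2C1 | intermediate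
19 | acrolein (prop-2-enal) | C=CC=O | starting material
20 | (1S,2S)-3-methyl-2-[(unit L)methyl]cyclohex-3-ene-1-carbaldehyde | C=C1C[C@H](C[C@@H]2C(C)=CCC[C@@H]2C=O)[C@@]2(C)CCC[C@@](C)(CO[Si](C)(C)C(C)(C)C)[C@@H]2C1 | intermediate
21 | (5S,6S)-5-ethynyl-1-methyl-6-[(unit L)methyl]cyclohex-1-ene | C=C1C[C@H](C[C@@H]2C(C)=CCC[C@@H]2C#C)[C@@]2(C)CCC[C@@](C)(CO[Si](C)(C)C(C)(C)C)[C@@H]2C1 | intermediate
22 | (E)-alkenyl(dimethyl)alane from 21 (AlMe2 on C12′, methyl C16′ on C13′) | C=C1C[C@H](C[C@@H]2C(C)=CCC[C@@H]2/C(C)=C/[Al](C)C)[C@@]2(C)CCC[C@@](C)(CO[Si](C)(C)C(C)(C)C)[C@@H]2C1 | intermediate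
23 | (5S,6S)-5-[(1E)-1-iodoprop-1-en-2-yl]-1-methyl-6-[(unit L)methyl]cyclohex-1-ene | C=C1C[C@H](C[C@@H]2C(C)=CCC[C@@H]2/C(C)=C/I)[C@@]2(C)CCC[C@@](C)(CO[Si](C)(C)C(C)(C)C)[C@@H]2C1 | intermediate
24 | (2E,6E)-farnesyl acetate | CC(=O)OC/C=C(\C)CC/C=C(\C)CCC=C(C)C | starting material
25 | (2E,6E,10E)-12-hydroxy-3,7,11-trimethyldodeca-2,6,10-trien-1-yl acetate | CC(=O)OC/C=C(\C)CC/C=C(\C)CC/C=C(\C)CO | intermediate
26 | (2E,6E)-9-[(2R,3R)-3-(hydroxymethyl)-3-methyloxiran-2-yl]-3,7-dimethylnona-2,6-dien-1-yl acetate | CC(=O)OC/C=C(\C)CC/C=C(\C)CC[C@H]1O[C@]1(C)CO | intermediate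
27 | tert-butyldimethylsilyl ether of 26 | CC(=O)OC/C=C(\C)CC/C=C(\C)CC[C@H]1O[C@]1(C)CO[Si](C)(C)C(C)(C)C | intermediate
28 | (3′α-hydroxy-unit R)methyl acetate | CC(=O)OC[C@@H]1C(=C)CC[C@H]2[C@@]1(C)CC[C@@H](O)[C@]2(C)CO[Si](C)(C)C(C)(C)C | intermediate
29 | 3′-O-(imidazol-1-ylcarbonothioyl) derivative of 28 | CC(=O)OC[C@@H]1C(=C)CC[C@H]2[C@@]1(C)CC[C@@H](OC(=S)n3ccnc3)[C@]2(C)CO[Si](C)(C)C(C)(C)C | intermediate
30 | (unit R)methyl acetate | CC(=O)OC[C@@H]1C(=C)CC[C@H]2[C@@]1(C)CCC[C@]2(C)CO[Si](C)(C)C(C)(C)C | intermediate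
31 | (unit R)methanol | OC[C@@H]1C(=C)CC[C@H]2[C@@]1(C)CCC[C@]2(C)CO[Si](C)(C)C(C)(C)C | intermediate
32 | (unit R)methyl iodide | IC[C@@H]1C(=C)CC[C@H]2[C@@]1(C)CCC[C@]2(C)CO[Si](C)(C)C(C)(C)C | intermediate
33 | [(unit R)methyl]zinc iodide | I[Zn]C[C@@H]1C(=C)CC[C@H]2[C@@]1(C)CCC[C@]2(C)CO[Si](C)(C)C(C)(C)C | intermediate
34 | (5S,6S)-1-methyl-6-[(unit L)methyl]-5-[(2E)-4-(unit R)but-2-en-2-yl]cyclohex-1-ene | C=C1C[C@H](C[C@@H]2C(C)=CCC[C@@H]2/C(C)=C/C[C@@H]2C(=C)CC[C@H]3[C@@]2(C)CCC[C@]3(C)CO[Si](C)(C)C(C)(C)C)[C@@]2(C)CCC[C@@](C)(CO[Si](C)(C)C(C)(C)C)[C@@H]2C1 | intermediate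
35 | 18,18′-diol (34 without the two silyl groups) | C=C1C[C@H](C[C@@H]2C(C)=CCC[C@@H]2/C(C)=C/C[C@@H]2C(=C)CC[C@H]3[C@@]2(C)CCC[C@]3(C)CO)[C@@]2(C)CCC[C@@](C)(CO)[C@@H]2C1 | intermediate
36 | 18,18′-dial | C=C1C[C@H](C[C@@H]2C(C)=CCC[C@@H]2/C(C)=C/C[C@@H]2C(=C)CC[C@H]3[C@@]2(C)CCC[C@]3(C)C=O)[C@@]2(C)CCC[C@@](C)(C=O)[C@@H]2C1 | intermediate
37 | CNP0240573.1 (18,18′-dioic acid) | C=C1C[C@H](C[C@@H]2C(C)=CCC[C@@H]2/C(C)=C/C[C@@H]2C(=C)CC[C@H]3[C@@]2(C)CCC[C@]3(C)C(=O)O)[C@@]2(C)CCC[C@@](C)(C(=O)O)[C@@H]2C1 | target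

**Step count and risks**

Total step count: 25. Longest linear sequence: 18 steps (steps 1–14, then 22–25); the right half takes steps 15–21.

Steps most likely to fail:

Step 7. The bicyclization may suffer from interception of the C4 or C10 radical by trivalent titanium before ring closure, from a 1,5-hydrogen shift of the doubly allylic C8–H to the C10 radical, and from too small a preference for the equatorial siloxymethyl orientation at C4. The fallback replaces the radical cascade by a cationic, stereospecific one and sets out from 7. Stille coupling of 7 with (E)-trimethyl[3-(tributylstannyl)prop-2-en-1-yl]silane would give (2E,6E,11E)-2,6-dimethyl-9-methylidene-13-(trimethylsilyl)trideca-2,6,11-trien-1-ol F1. Sharpless epoxidation with L-(+)-diethyl tartrate would give the (2S,3S)-epoxy alcohol F2, and silylation its tert-butyldimethylsilyl ether F3. MeAlCl2 in CH2Cl2 at −78 °C should open the epoxide heterolytically, with C5 attacking C4 anti to the leaving oxygen, so that the siloxymethyl group (trans to the chain on the epoxide) becomes equatorial by geometry rather than by size; the allylsilane then closes ring B through C9 to give the 3β-hydroxy C9-vinyl decalin F4. Deoxygenation as in step 8, through the imidazolyl thiocarbonate F5, would give the C9-vinyl decalin F6. Disiamylborane should add to the vinyl group only (trialkylborane F7), alkaline H2O2 would give the primary alcohol F8, and Dess–Martin oxidation of F8 returns to the route at 15.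

Step 12. The cycloaddition may leak to the regioisomer in which the formyl-bearing carbon bonds to C15 (the C13 methyl directs against the C11 substituent), may show incomplete endo and facial selectivity, and the product may epimerise next to the formyl group under amine catalysis. The fallback uses an auxiliary and a Lewis acid instead of the amine catalyst and sets out from 18. Cycloaddition with (4R)-3-acryloyl-4-benzyl-1,3-oxazolidin-2-one and Et2AlCl in CH2Cl2 at −78 °C (chelated s-cis acrylimide, one face blocked by the benzyl group, endo) would give the cis imide F9. LiBH4 removes the auxiliary to give the primary alcohol F10, and Dess–Martin oxidation returns to the route at 20.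

Step 22. Zinc insertion and transmetallation at the β-branched C11′ may be slow, so that protodemetallation and homocoupling compete with the cross-coupling. The fallback changes the organometallic partner and sets out from 32. Iodine–lithium exchange with t-BuLi in Et2O at −78 °C would give the alkyllithium F11, and trapping with B-methoxy-9-borabicyclo[3.3.1]nonane the lithium alkyl(methoxy)borate F12. B-alkyl Suzuki–Miyaura coupling of F12 with 23 (PdCl2(dppf), aq. K3PO4, DMF, rt) returns to the route at 34.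

**Further compounds**

F1 | step 7 | (2E,6E,11E)-2,6-dimethyl-9-methylidene-13-(trimethylsilyl)trideca-2,6,11-trien-1-ol | OC/C(C)=C/CC/C(C)=C/CC(=C)C/C=C/C[Si](C)(C)C
F2 | step 7 | {(2S,3S)-2-methyl-3-[(3E,8E)-3-methyl-6-methylidene-10-(trimethylsilyl)deca-3,8-dien-1-yl]oxiran-2-yl}methanol | C[Si](C)(C)C/C=C/CC(=C)C/C=C(\C)CC[C@@H]1O[C@@]1(C)CO
F3 | step 7 | tert-butyldimethylsilyl ether of F2 | C[Si](C)(C)C/C=C/CC(=C)C/C=C(\C)CC[C@@H]1O[C@@]1(C)CO[Si](C)(C)C(C)(C)C
F4 | step 7 | 9-vinyl-3β-hydroxy-unit L (vinyl on C9, β) | C=C1C[C@H](C=C)[C@@]2(C)CC[C@H](O)[C@@](C)(CO[Si](C)(C)C(C)(C)C)[C@@H]2C1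
F5 | step 7 | 3β-O-(imidazol-1-ylcarbonothioyl) derivative of F4 | C=C1C[C@H](C=C)[C@@]2(C)CC[C@H](OC(=S)n3ccnc3)[C@@](C)(CO[Si](C)(C)C(C)(C)C)[C@@H]2C1
F6 | step 7 | 9-vinyl-unit L | C=C1C[C@H](C=C)[C@@]2(C)CCC[C@@](C)(CO[Si](C)(C)C(C)(C)C)[C@@H]2C1
F7 | step 7 | bis(3-methylbutan-2-yl)[2-(unit L)ethyl]borane | C=C1C[C@H](CCB(C(C)C(C)C)C(C)C(C)C)[C@@]2(C)CCC[C@@](C)(CO[Si](C)(C)C(C)(C)C)[C@@H]2C1
F8 | step 7 | 2-(unit L)ethanol | C=C1C[C@H](CCO)[C@@]2(C)CCC[C@@](C)(CO[Si](C)(C)C(C)(C)C)[C@@H]2C1
F9 | step 12 | (4R)-4-benzyl-3-{(1S,2S)-3-methyl-2-[(unit L)methyl]cyclohex-3-ene-1-carbonyl}-1,3-oxazolidin-2-one | C=C1C[C@H](C[C@@H]2C(C)=CCC[C@@H]2C(=O)N3[C@H](Cc4ccccc4)COC3=O)[C@@]2(C)CCC[C@@](C)(CO[Si](C)(C)C(C)(C)C)[C@@H]2C1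
F10 | step 12 | {(1S,2S)-3-methyl-2-[(unit L)methyl]cyclohex-3-en-1-yl}methanol | C=C1C[C@H](C[C@@H]2C(C)=CCC[C@@H]2CO)[C@@]2(C)CCC[C@@](C)(CO[Si](C)(C)C(C)(C)C)[C@@H]2C1
F11 | step 22 | [(unit R)methyl]lithium | [Li]C[C@@H]1C(=C)CC[C@H]2[C@@]1(C)CCC[C@]2(C)CO[Si](C)(C)C(C)(C)C
F12 | step 22 | lithium 9-methoxy-9-[(unit R)methyl]-9-boranuidabicyclo[3.3.1]nonane | [Li+].CO[B-]1(C[C@@H]2C(=C)CC[C@H]3[C@@]2(C)CCC[C@]3(C)CO[Si](C)(C)C(C)(C)C)C2CCCC1CCC2
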